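## Analysis of the target

The target is a flavanone: a chroman-4-one (ring C: O1, C2, C3, C4; fused benzene ring A: C4a, C5, C6, C7, C8, C8a) with a 2,6-dimethoxyphenyl group (ring B) on C2. The only stereocentre is C2 (S), a benzylic ether carbon β to the C4 ketone. It is labile in two ways: base opens ring C by retro-oxa-Michael reaction through the C3 enolate, and acid can ionise the C2–O1 bond because ring B carries two ortho-methoxy donors. Ring A is pentasubstituted: free 5-OH (hydrogen-bonded to the C4 carbonyl), 7-OMe, 8-OMe, O1 on C8a and the acyl carbon on C4a, with C6 the only CH and the 5-OH para to the 8-OMe. A classical assembly has to tell three or four phenolic oxygens apart on one ring and faces the 6,7- versus 7,8-dimethoxy ambiguity when an open precursor with two ortho-hydroxyls closes. Ring B is di-ortho-substituted, which hinders any bond formation at C2 by conjugate addition. The feature used here is the C4a=C8a bond of ring A: with O1 on C8a and the C4 carbonyl on C4a it is the enone double bond of a 2-aryl-2,3-dihydro-4H-pyran-4-one, the standard product of an asymmetric hetero-Diels–Alder reaction. The other four ring-A carbons, C5(OH), C6(H), C7(OMe) and C8(OMe), map atom for atom onto a semisquarate-derived cyclobutenone.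

## Retrosynthetic reasoning

17 to 14. Ring A is opened at C4a–C5 and its carbons C5–C8 are folded back into a four-membered ring. The precursor is cyclobutenone 14, in which C8 (the sp3 carbon, bearing OMe) is already bonded to C8a, which is C6 of the dihydropyranone. The forward reaction is a thermal ring expansion: 4π opening to dienylketene 15, 6π closure to dienone 16, tautomerisation to the phenol. The cut is placed here because the connectivity of 14 fixes every ring-A substituent, so no phenol has to be differentiated. It also means the flavanone appears only in the last step, under neutral conditions without base, acid or oxidant.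

14 to 12 via 13. The C4 ketone of 14 is traced back to a silyl-protected allylic alcohol. This detour is needed because the C8–C8a bond is made with a vinyl anion, which an enolisable ketone would not survive. The forward steps are a desilylation and an allylic alcohol oxidation, both carried out before any phenol exists.

12 to 6 and 9. The C8–C8a bond is cut. Forward, enol ether 6 is deprotonated at C6 to vinyllithium 10, which adds to methyl semisquarate 9 at the carbonyl next to the methoxy-bearing carbon; the resulting alkoxide 11 is O-methylated in the same flask. The regiochemistry of this addition decides the final pattern: it places the cyclobutenone CH where C6 of the target will be and the two methoxy groups where C7 and C8 will be.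

9 to 7. Semisquarate 9 comes from commercial dimethyl squarate 7 by mono-reduction to 8 and acid-induced loss of methanol, a one-step desymmetrisation.

6 to 4 via 5. The silyl ether is traced back to dihydropyranone 4 by 1,2-reduction and silylation. The C4 configuration set here is lost again at 14 and does not matter.

4 to 1 and 2. Ring C is cut at O1–C8a and C2–C3 (flavanone numbering). Forward, an enantioselective hetero-Diels–Alder reaction of aldehyde 1 with siloxydiene 2 forms ring C and sets C2 in one operation from two commercial compounds, before ring A exists. No later step breaks or forms a bond at C2.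

## Alternatives that were turned down

Alternative 1: the textbook route. Disconnection of O1–C2 and of the C3–C2 chain back to acetophenone A1 and aldehyde 1. Forward, Claisen–Schmidt condensation gives chalcone A2, and the key step is an enantioselective intramolecular oxa-Michael cyclisation of A2. It was turned down for three reasons.
- A2 has two ortho-hydroxyls. Closure through the other one gives the 5-hydroxy-6,7-dimethoxy isomer, and the two flavanones interconvert by ring opening (Wessely–Moser rearrangement), so one hydroxyl would need protection and extra steps.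
- The oxa-Michael step is reversible, and the enolate pathway that forms C2–O1 also racemises it. Catalytic asymmetric versions usually need an activating group on C3 that has to be installed and removed, and the di-ortho-substituted ring B twists the styryl unit and shields the β-carbon.
- A1 is not a commodity; its four oxygens require several selective steps on a phloroacetophenone core. The route is therefore no shorter and its stereocontrol is weaker.

Alternative 2: disconnection of the C2–C1' bond. The forward key step is a rhodium- or palladium-catalysed enantioselective conjugate addition of boronic acid A4 to chromone A3. It was turned down because A4 belongs to the di-ortho-alkoxy arylboronic acids, which protodeboronate fastest, and a di-ortho-substituted aryl group must be delivered to the β-carbon of a β-oxygenated enone, the most hindered case for this reaction. The peri 5-oxygen of A3 can also bind the catalyst, and A3 still has to be made from A1, so the ring-A problem is not solved.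

Alternative 3: disconnection of C4a–C5, C5–C6 and C7–C8, a Dötz benzannulation. Vinyllithium 10 would be converted into the pentacarbonylchromium carbene complex A5, which would react with alkyne A6 and one carbonyl ligand to build ring A. It was turned down on regiochemistry: a terminal alkyne places its substituent next to the new phenol carbon, so the methoxy group of A6 would end on C6 instead of C7. Correcting this would need a surrogate alkyne and further steps. The route also uses stoichiometric chromium and delivers the phenol at the alcohol oxidation level, so C4 would have to be oxidised next to an electron-rich phenol. The cyclobutenone ring expansion fixes the same pattern by connectivity alone.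

Key step: step 8

Assumptions (remarks on the chemistry): in step 1 the ligand antipode is the one that directs the diene to the Si face of 1, which corresponds to (S) at C2. Compounds 5 and 6 are written as the expected cis (2S,4S) isomers; any trans epimer converges at 14. The cyclobutenone quaternary carbon in 11–14 is an epimer mixture of no consequence.

## Route

Step 1
Reactants: 1 2,6-dimethoxybenzaldehyde; 2 (E)-1-methoxy-3-(trimethylsilyloxy)buta-1,3-diene
Product: 4 (2S)-2-(2,6-dimethoxyphenyl)-2,3-dihydro-4H-pyran-4-one, via aldol silyl ether 3 (not isolated)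
Conditions: Ti(OiPr)4 (10 mol%), H8-BINOL (12 mol%, antipode for Si-face attack), 4 Å MS, toluene, 0 °C; then TFA (cat.), CH2Cl2, 0 °C
Reagents that add atoms: none
Why: Catalytic enantioselective hetero-Diels–Alder reaction by the Mukaiyama aldol–cyclisation pathway; the chiral titanium binaphtholate shields one aldehyde face so that C–C bond formation on the Si face sets C2 as (S), and brief acid treatment closes the ring through the carbinol oxygen with loss of methanol, leaving the C2–O bond intact.

Step 2
Reactants: 4 (2S)-2-(2,6-dimethoxyphenyl)-2,3-dihydro-4H-pyran-4-one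
Product: 5 (2S,4S)-2-(2,6-dimethoxyphenyl)-3,4-dihydro-2H-pyran-4-ol
Conditions: NaBH4, CeCl3·7H2O, MeOH, −78 → −40 °C
Reagents that add atoms: none
Why: Luche reduction gives clean 1,2-reduction of the vinylogous ester; axial hydride delivery should give mainly the cis alcohol, whose configuration is erased in step 7, and C2 is not touched.

Step 3
Reactants: 5 (2S,4S)-2-(2,6-dimethoxyphenyl)-3,4-dihydro-2H-pyran-4-ol
Product: 6 triisopropyl{[(2S,4S)-2-(2,6-dimethoxyphenyl)-3,4-dihydro-2H-pyran-4-yl]oxy}silane
Conditions: TIPSOTf, 2,6-lutidine, CH2Cl2, −78 → 0 °C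
Reagents that add atoms: triisopropylsilyl trifluoromethanesulfonate, CC(C)[Si](OS(=O)(=O)C(F)(F)F)(C(C)C)C(C)C
Why: Buffered silylation of a secondary allylic alcohol; the bulky triisopropylsilyl ether is the group of choice for the lithiation that follows because it resists silyl migration and deprotonation on silicon.

Step 4
Reactants: 7 dimethyl squarate (3,4-dimethoxycyclobut-3-ene-1,2-dione)
Product: 9 3-methoxycyclobut-3-ene-1,2-dione, via hydroxycyclobutenone 8 (not isolated)
Conditions: LiAlH(OtBu)3, THF, −78 → 0 °C; then 6 M HCl, CH2Cl2, 0 °C → rt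
Reagents that add atoms: water, O
Why: Known reductive desymmetrisation of a squarate diester: one 1,2-hydride addition gives 8, aqueous acid ionises the carbinol, water adds to the resulting methoxy-stabilised cation and methanol is lost, leaving the semisquarate ester.

Step 5
Reactants: 6 triisopropyl{[(2S,4S)-2-(2,6-dimethoxyphenyl)-3,4-dihydro-2H-pyran-4-yl]oxy}silane; 9 3-methoxycyclobut-3-ene-1,2-dione
Product: 12 3,4-dimethoxy-4-[(2S,4S)-2-(2,6-dimethoxyphenyl)-4-(triisopropylsilyloxy)-3,4-dihydro-2H-pyran-6-yl]cyclobut-2-en-1-one, via vinyllithium 10 (not isolated), via lithium alkoxide 11 (not isolated)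
Conditions: t-BuLi (3 equiv), THF, −78 → 0 °C; then 9, THF, −78 °C; then MeOTf, −78 → 0 °C
Reagents that add atoms: methyl trifluoromethanesulfonate, COS(=O)(=O)C(F)(F)F
Why: α-Lithiation of a cyclic enol ether at C6 (as for C1-lithiated glycals; excess base is consumed by THF at 0 °C), then 1,2-addition to C2 of 9, the carbonyl next to the methoxy-bearing carbon, which is more electrophilic because it is not part of the vinylogous ester; the alkoxide is O-methylated in situ, and the new quaternary carbon forms as an inconsequential epimer mixture.

Step 6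
Reactants: 12 3,4-dimethoxy-4-[(2S,4S)-2-(2,6-dimethoxyphenyl)-4-(triisopropylsilyloxy)-3,4-dihydro-2H-pyran-6-yl]cyclobut-2-en-1-one
Product: 13 4-[(2S,4S)-2-(2,6-dimethoxyphenyl)-4-hydroxy-3,4-dihydro-2H-pyran-6-yl]-3,4-dimethoxycyclobut-2-en-1-one
Conditions: TBAF, AcOH, THF, 0 °C → rt
Reagents that add atoms: none
Why: Fluoride cleavage of the silyl ether, buffered with acetic acid so that neither the cyclobutenone nor the acid-sensitive enol ether meets strong base or acid.

Step 7
Reactants: 13 4-[(2S,4S)-2-(2,6-dimethoxyphenyl)-4-hydroxy-3,4-dihydro-2H-pyran-6-yl]-3,4-dimethoxycyclobut-2-en-1-one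
Product: 14 4-[(2S)-2-(2,6-dimethoxyphenyl)-4-oxo-3,4-dihydro-2H-pyran-6-yl]-3,4-dimethoxycyclobut-2-en-1-one
Conditions: DMP (1,1,1-triacetoxy-1,1-dihydro-1,2-benziodoxol-3(1H)-one), NaHCO3, CH2Cl2, 0 °C → rt
Reagents that add atoms: none
Why: Buffered periodinane oxidation of a secondary allylic alcohol to the vinylogous ester ketone; both C4 epimers converge and no phenol is yet present to compete.

Step 8
Reactants: 14 4-[(2S)-2-(2,6-dimethoxyphenyl)-4-oxo-3,4-dihydro-2H-pyran-6-yl]-3,4-dimethoxycyclobut-2-en-1-one
Product: 17 (2S)-5-hydroxy-7,8,2',6'-tetramethoxyflavanone, via dienylketene 15 (not isolated), via cyclohexadienone 16 (not isolated)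
Conditions: toluene (degassed, 0.01 M), 110 °C
Reagents that add atoms: none
Why: Thermal ring expansion of a 4-alkenyl-4-alkoxycyclobutenone (Moore rearrangement). Heating cleaves the C1–C4 bond of the cyclobutenone by conrotatory 4π electrocyclic opening, and the 4-methoxy donor rotates outward (torquoselectivity), which places the pyranonyl group cis to the ketene in dienylketene 15. A thermal disrotatory 6π electrocyclisation then joins the ketene carbon to C5 of the pyranone, the nucleophilic α-carbon of the vinylogous ester, closing ring A and forming the C4a–C5 bond in dienone 16. In 16 the C4a hydrogen lies between two carbonyl groups, so it should tautomerise at once to the hydrogen-bonded 5-phenol; the transient C4a stereocentre disappears and aromatisation makes the sequence irreversible. The step needs no regioselectivity of its own: the former cyclobutenone carbons C1, C2, C3 and C4 become C5(OH), C6(H), C7(OMe) and C8(OMe) by connectivity. The one selectivity required is the outward rotation of the methoxy group, which the donor substituent secures. No stereocentre is created; C2 takes no part in the bond reorganisation and the medium is neutral and aprotic, so neither retro-oxa-Michael opening nor ionisation at C2 should occur. The closest known reaction type is the same expansion of squarate-derived cyclobutenones carrying a cyclic α-alkoxyvinyl group at C4, which gives chromans and related annulated hydroquinone ethers.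

## Compound list

1 | 2,6-dimethoxybenzaldehyde | COc1cccc(OC)c1C=O | starting material
2 | (E)-1-methoxy-3-(trimethylsilyloxy)buta-1,3-diene | CO/C=C/C(=C)O[Si](C)(C)C | starting material
3 | (1E,5S)-5-(2,6-dimethoxyphenyl)-1-methoxy-5-(trimethylsilyloxy)pent-1-en-3-one | CO/C=C/C(=O)C[C@H](O[Si](C)(C)C)c1c(OC)cccc1OC | intermediate
4 | (2S)-2-(2,6-dimethoxyphenyl)-2,3-dihydro-4H-pyran-4-one | O=C1C=CO[C@H](c2c(OC)cccc2OC)C1 | intermediate
5 | (2S,4S)-2-(2,6-dimethoxyphenyl)-3,4-dihydro-2H-pyran-4-ol | O[C@@H]1C=CO[C@H](c2c(OC)cccc2OC)C1 | intermediate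
6 | triisopropyl{[(2S,4S)-2-(2,6-dimethoxyphenyl)-3,4-dihydro-2H-pyran-4-yl]oxy}silane | CC(C)[Si](O[C@@H]1C=CO[C@H](c2c(OC)cccc2OC)C1)(C(C)C)C(C)C | intermediate
7 | dimethyl squarate (3,4-dimethoxycyclobut-3-ene-1,2-dione) | COC1=C(OC)C(=O)C1=O | starting material
8 | 4-hydroxy-2,3-dimethoxycyclobut-2-en-1-one | COC1=C(OC)C(O)C1=O | intermediate
9 | 3-methoxycyclobut-3-ene-1,2-dione (methyl semisquarate) | COC1=CC(=O)C1=O | intermediate
10 | [(2S,4S)-2-(2,6-dimethoxyphenyl)-4-(triisopropylsilyloxy)-3,4-dihydro-2H-pyran-6-yl]lithium | [Li]C1=C[C@@H](O[Si](C(C)C)(C(C)C)C(C)C)C[C@@H](c2c(OC)cccc2OC)O1 | intermediate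
11 | lithium 1-[(2S,4S)-2-(2,6-dimethoxyphenyl)-4-(triisopropylsilyloxy)-3,4-dihydro-2H-pyran-6-yl]-2-methoxy-4-oxocyclobut-2-en-1-olate | [Li+].[O-]C1(C(=O)C=C1OC)C1=C[C@@H](O[Si](C(C)C)(C(C)C)C(C)C)C[C@@H](c2c(OC)cccc2OC)O1 | intermediate
12 | 3,4-dimethoxy-4-[(2S,4S)-2-(2,6-dimethoxyphenyl)-4-(triisopropylsilyloxy)-3,4-dihydro-2H-pyran-6-yl]cyclobut-2-en-1-one | COC1=CC(=O)C1(OC)C1=C[C@@H](O[Si](C(C)C)(C(C)C)C(C)C)C[C@@H](c2c(OC)cccc2OC)O1 | intermediate
13 | 4-[(2S,4S)-2-(2,6-dimethoxyphenyl)-4-hydroxy-3,4-dihydro-2H-pyran-6-yl]-3,4-dimethoxycyclobut-2-en-1-one | COC1=CC(=O)C1(OC)C1=C[C@@H](O)C[C@@H](c2c(OC)cccc2OC)O1 | intermediate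
14 | 4-[(2S)-2-(2,6-dimethoxyphenyl)-4-oxo-3,4-dihydro-2H-pyran-6-yl]-3,4-dimethoxycyclobut-2-en-1-one | COC1=CC(=O)C1(OC)C1=CC(=O)C[C@@H](c2c(OC)cccc2OC)O1 | intermediate
15 | (3Z)-4-[(2S)-2-(2,6-dimethoxyphenyl)-4-oxo-3,4-dihydro-2H-pyran-6-yl]-3,4-dimethoxybuta-1,3-dien-1-one | O=C=C/C(OC)=C(/OC)C1=CC(=O)C[C@@H](c2c(OC)cccc2OC)O1 | intermediate
16 | (2S)-2-(2,6-dimethoxyphenyl)-7,8-dimethoxy-2,3-dihydro-4H-chromene-4,5(4aH)-dione | COC1=CC(=O)C2C(=O)C[C@@H](c3c(OC)cccc3OC)OC2=C1OC | intermediate
17 | (2S)-5-hydroxy-7,8,2',6'-tetramethoxyflavanone | COc1cc(O)c2c(c1OC)O[C@H](c1c(OC)cccc1OC)CC2=O | target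

## Step count and risk assessment

Total step count: 8. Longest linear sequence: 7 steps (1 → 4 → 5 → 6 → 12 → 13 → 14 → 17); step 4 is a one-step side branch.

Step 8 (key step). The most likely failure is slow 6π closure, because the alkenyl partner is an electron-poor vinylogous ester, so that the ketene oligomerises. A second possibility is thermal erosion of the C2 configuration through reversible opening of the product. The fallback is to run the ring expansion one stage earlier, on the electron-rich enol ether, and to adjust C4 afterwards. It sets out from 12. Thermolysis in toluene at 110 °C should give (2S,4S)-2-(2,6-dimethoxyphenyl)-7,8-dimethoxy-4-(triisopropylsilyloxy)chroman-5-ol F1. TBAF would then release (2S,4S)-2-(2,6-dimethoxyphenyl)-7,8-dimethoxychromane-4,5-diol F2, and activated MnO2 in CH2Cl2 would oxidise the benzylic C4 alcohol, which comes back to the route at 17. This order also removes the fluoride and oxidation steps from the cyclobutenone series.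

Step 5. The most likely failure is unselective deprotonation: t-BuLi may also attack the benzylic C2–H or ring B, which would cost enantiopurity and conversion. The fallback replaces direct vinyl deprotonation by an anomeric sulfone. It sets out from 6. Addition of benzenesulfinic acid across the enol ether (CH2Cl2, rt) should give triisopropyl{[(2S,4S,6RS)-2-(2,6-dimethoxyphenyl)-6-(phenylsulfonyl)tetrahydro-2H-pyran-4-yl]oxy}silane F3, in which only the sulfonyl-activated C6–H is acidic towards n-BuLi at −78 °C. Addition of that anion to 9 and O-methylation with MeOTf would give 3,4-dimethoxy-4-[(2RS,4S,6S)-6-(2,6-dimethoxyphenyl)-2-(phenylsulfonyl)-4-(triisopropylsilyloxy)tetrahydro-2H-pyran-2-yl]cyclobut-2-en-1-one F4. On warming with i-Pr2NEt this should lose benzenesulfinic acid and regenerate the enol ether, which comes back to the route at 12.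

Step 1. The most likely failure is low conversion and facial selectivity with a di-ortho-substituted, electron-rich aldehyde. Acid-induced ionisation at the doubly activated benzylic carbon during cyclisation could also erode the enantiomeric purity. The fallback is resolution in place of asymmetric catalysis. It sets out from 1 and 2. Cyclocondensation promoted by BF3·OEt2 (CH2Cl2, −78 °C) would give racemic 2-(2,6-dimethoxyphenyl)-2,3-dihydro-4H-pyran-4-one F5, which would be separated on a preparative chiral stationary phase and comes back to the route at 4.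

Step 6. The most likely failure is degradation of the strained, electrophilic cyclobutenone by basic fluoride during the slow cleavage of a secondary triisopropylsilyl ether. The fallback replaces fluoride unmasking by mild acetal hydrolysis. It sets out from 5. 2-Methoxypropene with catalytic PPTS (CH2Cl2, 0 °C) would give (2S,4S)-2-(2,6-dimethoxyphenyl)-4-[(2-methoxypropan-2-yl)oxy]-3,4-dihydro-2H-pyran F6. Lithiation, addition to 9 and O-methylation as in step 5 would give 3,4-dimethoxy-4-{(2S,4S)-2-(2,6-dimethoxyphenyl)-4-[(2-methoxypropan-2-yl)oxy]-3,4-dihydro-2H-pyran-6-yl}cyclobut-2-en-1-one F7. PPTS in MeOH at 0 °C would then release the alcohol, which comes back to the route at 13.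

## Further compounds

F1 | step 8 | (2S,4S)-2-(2,6-dimethoxyphenyl)-7,8-dimethoxy-4-(triisopropylsilyloxy)chroman-5-ol | COc1cc(O)c2c(c1OC)O[C@H](c1c(OC)cccc1OC)C[C@@H]2O[Si](C(C)C)(C(C)C)C(C)C
F2 | step 8 | (2S,4S)-2-(2,6-dimethoxyphenyl)-7,8-dimethoxychromane-4,5-diol | COc1cc(O)c2c(c1OC)O[C@H](c1c(OC)cccc1OC)C[C@@H]2O
F3 | step 5 | triisopropyl{[(2S,4S,6RS)-2-(2,6-dimethoxyphenyl)-6-(phenylsulfonyl)tetrahydro-2H-pyran-4-yl]oxy}silane | CC(C)[Si](O[C@@H]1CC(S(=O)(=O)c2ccccc2)O[C@H](c2c(OC)cccc2OC)C1)(C(C)C)C(C)C
F4 | step 5 | 3,4-dimethoxy-4-[(2RS,4S,6S)-6-(2,6-dimethoxyphenyl)-2-(phenylsulfonyl)-4-(triisopropylsilyloxy)tetrahydro-2H-pyran-2-yl]cyclobut-2-en-1-one | COC1=CC(=O)C1(OC)C1(S(=O)(=O)c2ccccc2)C[C@@H](O[Si](C(C)C)(C(C)C)C(C)C)C[C@@H](c2c(OC)cccc2OC)O1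
F5 | step 1 | racemic 2-(2,6-dimethoxyphenyl)-2,3-dihydro-4H-pyran-4-one | O=C1C=COC(c2c(OC)cccc2OC)C1
F6 | step 6 | (2S,4S)-2-(2,6-dimethoxyphenyl)-4-[(2-methoxypropan-2-yl)oxy]-3,4-dihydro-2H-pyran | COC(C)(C)O[C@@H]1C=CO[C@H](c2c(OC)cccc2OC)C1
F7 | step 6 | 3,4-dimethoxy-4-{(2S,4S)-2-(2,6-dimethoxyphenyl)-4-[(2-methoxypropan-2-yl)oxy]-3,4-dihydro-2H-pyran-6-yl}cyclobut-2-en-1-one | COC1=CC(=O)C1(OC)C1=C[C@@H](OC(C)(C)OC)C[C@@H](c2c(OC)cccc2OC)O1
A1 | alternative 1 | 1-(2,6-dihydroxy-3,4-dimethoxyphenyl)ethan-1-one | CC(=O)c1c(O)cc(OC)c(OC)c1O
A2 | alternative 1 | (E)-1-(2,6-dihydroxy-3,4-dimethoxyphenyl)-3-(2,6-dimethoxyphenyl)prop-2-en-1-one | COc1cc(O)c(C(=O)/C=C/c2c(OC)cccc2OC)c(O)c1OC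
A3 | alternative 2 | 5-hydroxy-7,8-dimethoxy-4H-chromen-4-one | COc1cc(O)c2c(=O)ccoc2c1OC
A4 | alternative 2 | (2,6-dimethoxyphenyl)boronic acid | COc1cccc(OC)c1B(O)O
A5 | alternative 3 | pentacarbonyl{methoxy[(2S,4S)-2-(2,6-dimethoxyphenyl)-4-(triisopropylsilyloxy)-3,4-dihydro-2H-pyran-6-yl]methylidene}chromium | O=C=[Cr](=C=O)(=C=O)(=C=O)(=C=O)=C(OC)C1=C[C@@H](O[Si](C(C)C)(C(C)C)C(C)C)C[C@@H](c2c(OC)cccc2OC)O1
A6 | alternative 3 | methoxyethyne | COC#C
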